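The amounts of target in two earlier runs, both at 0.90 equiv of coupling partner, differed, and I wanted the height and time of the peak in a flask between them.

| flask | substrate | coupling partner | remark | time |
|---|---|---|---|---|
| south-east | 0.10 M | 0.90 equiv | run made earlier |  |
| north-west | 0.40 M | 0.90 equiv | run made earlier |  |
| flask | 0.20 M | 0.900 equiv |  | 20 h |

| run | time / h | target / % |
|---|---|---|
| south-east | 1.00 | 4 |
| south-east | 2.00 | 9 |
| south-east | 4.00 | 10 |
| south-east | 6.00 | 9 |
| south-east | 12.0 | 7 |
| south-east | 20.0 | 1 |
| north-west | 1.00 | 16 |
| north-west | 2.00 | 26 |
| north-west | 4.00 | 26 |
| north-west | 6.00 | 28 |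
| north-west | 12.0 | 23 |
| north-west | 20.0 | 11 |

(each reading ± 2 percentage points)

- a reading or a percentage of target counts all its forms, free or not

1. the best time, 20 h at the latest, for target
2. the amount of target, in percent of the substrate charged, at that time

After 1.00 h, the south-east run showed 4% and the north-west run 16%. Their ratio of 4.00, rough with a scatter of 2 percentage points on each reading, lay near the ratio of their partner concentrations, 0.0900 M and 0.360 M. Substrate rose by the same factor at fixed equivalents, so these runs did not tell the two charges apart.

In the middle both runs stood flat, and their highest readings, 10% at 4.00 h and 28% at 6.00 h, differed by a smaller ratio than the partner concentrations. I carried that bend as the height exponent, the slope in logarithms of peak target against partner concentration at fixed equivalents, an apparent order: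

log(28% / 10%) / log(0.360 M / 0.0900 M) = 0.743

For the flask, with partner at 0.180 M, I reckoned:

10% × (0.180 M / 0.0900 M)^0.743 = 16.7%

Late on, target fell. At 20.0 h the south-east run held 1% and the north-west run 11%, the south-east run keeping the smaller share of its peak. I placed the flask's best between the times of the two highest readings, 4.00 h and 6.00 h.

The forecast gave 17% (14% to 20%) at 4 h (2.5 h to 6.5 h), warning that “the peak time is poorly defined because the plateau is flat within the scatter”.

The flask gave 18.5% at 4.56 h, inside both forecast ranges, and at that moment it also held 42.0% of side product. My height of 16.7% fell 1.8 points short, beside a scatter of 2 points in the readings behind the exponent.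

    substrate + coupling partner ⇌ target (K = 2.80 M⁻¹, k = 0.730 M⁻¹ h⁻¹)
    substrate → side product (k = 0.160 h⁻¹)
    target → over-reaction product (k = 8.70 × 10⁻⁵ h⁻¹)
    substrate + target ⇌ idle adduct, settled at all times (K = 4.40 M⁻¹)

The neighbour flask, cut to 0.230 equiv of coupling partner at the same substrate charge, had partner at 0.0460 M, below both runs. The exponent, read from both runs at fixed equivalents and here stretched to other equivalents, gave 6.07% when set on the south-east peak reading. Its computed best was 5.58%.

The readings stem from a simulated flask for substances that don't exist.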